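**Plan**
- Retrosynthesis: after removal of three silyl ethers, the pyranone ring is cut at C2–C3 and at C4–C4a. This gives an aryloxymethyl electrophile (ring A with O1 and C2) and a chiral arylacetyl thioimide (ring B with C3 and C4), which go back to 2‑iodoresorcinol and 2,4‑dihydroxyacetophenone.
- Enabling feature: ring A is a phloroglucinol in which O1 lies para to the prenylated C6. The ether precursor therefore has a mirror plane through O1/C8a/C6, and its two ortho carbons (future C4a and C8) are equivalent and activated by three oxygens, so 6‑ versus 8‑prenyl regiochemistry cannot arise. C2 is a formaldehyde‑level carbon on O1 and C3 a benzylic α‑acyl carbon, so C2=O1–C8a=C4a (oxadiene cation) and C3=C4 (enolate) form a latent [4+2] pair.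
- Forward: ring A fragment by Mg/Cu prenylation, Ir C–H borylation/oxidation para to the prenyl group, and pivaloyloxymethyl ether formation. Ring B fragment by iodination, oxidative 1,2‑aryl shift to the arylacetate, Suzuki alkenylation and thioimide formation.
- The pyranone ring is formed last, in one flask: titanium‑enolate alkylation (C2–C3), then Friedel–Crafts acyl transfer (C4–C4a) with loss of the auxiliary; buffered fluoride then frees the three phenols.
- Stereochemistry: C3 (S) comes from the (R)‑4‑benzylthiazolidine‑2‑thione auxiliary in the alkylation; the E alkene comes from a stereodefined alkenylboronate.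

Key step: step 12

Assumption: boronate 15 is taken as commercial (otherwise it is the hydroboration product of 3‑methylbut‑1‑yne with pinacolborane); the descriptor derived from the given SMILES is (3S).

**Step 1**
Reactants: 1 2‑iodobenzene‑1,3‑diol (2‑iodoresorcinol)
Product: 2 1,3‑bis(tert‑butyldimethylsilyloxy)‑2‑iodobenzene
Conditions: TBSCl (2.3 eq), imidazole, DMF, rt
Reagents that add atoms: tert‑butyldimethylsilyl chloride, CC(C)(C)[Si](C)(C)Cl
Why: Imidazole‑promoted silyl ether formation on both phenols gives a protection that is stable to organomagnesium reagents and Lewis acid and is removed by fluoride at the end.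

**Step 2**
Reactants: 2 1,3‑bis(tert‑butyldimethylsilyloxy)‑2‑iodobenzene; 3 1‑bromo‑3‑methylbut‑2‑ene (prenyl bromide)
Product: 5 1,3‑bis(tert‑butyldimethylsilyloxy)‑2‑(3‑methylbut‑2‑enyl)benzene, via arylmagnesium chloride 4 (not isolated)
Conditions: i‑PrMgCl·LiCl (1.15 eq), THF, 0 °C → rt; then CuI (10 mol %), 3 (1.3 eq), −20 °C → rt
Reagents that add atoms: none
Why: Iodine–magnesium exchange with the turbo‑Grignard reagent followed by copper‑catalysed allylic substitution at the primary carbon of prenyl bromide should place the prenyl group between the two oxygens, magnesium being used instead of lithium to suppress retro‑Brook silyl migration.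

**Step 3**
Reactants: 5 1,3‑bis(tert‑butyldimethylsilyloxy)‑2‑(3‑methylbut‑2‑enyl)benzene
Product: 7 3,5‑bis(tert‑butyldimethylsilyloxy)‑4‑(3‑methylbut‑2‑enyl)phenol, via arylboronate 6 (not isolated)
Conditions: [Ir(OMe)(cod)]2 (1.5 mol %), dtbpy (3 mol %), B2pin2 (1.0 eq), THF, 60 °C; then Me3NO (3 eq), THF, 50 °C; aqueous work‑up
Reagents that add atoms: trimethylamine N‑oxide, C[N+](C)(C)[O-]
Why: Iridium‑catalysed C–H borylation (Hartwig–Miyaura type) is sterically governed and should take the only ring C–H without an ortho substituent, para to the prenyl group, and amine‑oxide oxidation of the boronate then installs the third oxygen under neutral conditions that spare silyl ethers and alkene.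

**Step 4**
Reactants: 7 3,5‑bis(tert‑butyldimethylsilyloxy)‑4‑(3‑methylbut‑2‑enyl)phenol; 8 chloromethyl pivalate
Product: 9 [3,5‑bis(tert‑butyldimethylsilyloxy)‑4‑(3‑methylbut‑2‑enyl)phenoxy]methyl pivalate
Conditions: NaH (1.05 eq), NaI (cat.), THF/DMF, 0 °C → rt
Reagents that add atoms: none
Why: Williamson‑type O‑alkylation of the sodium phenoxide with the iodide‑activated acyloxymethyl chloride should give the pivaloyloxymethyl ether, a stable precursor of the aryloxymethyl cation whose hindered ester resists acyl transfer.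

**Step 5**
Reactants: 10 1‑(2,4‑dihydroxyphenyl)ethanone (2,4‑dihydroxyacetophenone)
Product: 11 1‑(2,4‑dihydroxy‑3‑iodophenyl)ethanone
Conditions: I2, HIO3, EtOH/H2O, rt
Reagents that add atoms: iodine, II; iodic acid, OI(=O)=O
Why: Electrophilic aromatic iodination of this chelated 2,4‑dihydroxyaryl ketone is known to go to C‑3, the position ortho to both hydroxyls.

**Step 6**
Reactants: 11 1‑(2,4‑dihydroxy‑3‑iodophenyl)ethanone
Product: 12 1‑[2‑hydroxy‑3‑iodo‑4‑(triisopropylsilyloxy)phenyl]ethanone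
Conditions: TIPSCl (1.05 eq), imidazole, DMF, 0 °C → rt
Reagents that add atoms: triisopropylsilyl chloride, CC(C)[Si](Cl)(C(C)C)C(C)C
Why: Selective phenol silylation should take the free 4‑OH, because the 2‑OH is hydrogen‑bonded to the acetyl group and flanked by iodine and acetyl.

**Step 7**
Reactants: 12 1‑[2‑hydroxy‑3‑iodo‑4‑(triisopropylsilyloxy)phenyl]ethanone
Product: 13 1‑[3‑iodo‑2‑methoxy‑4‑(triisopropylsilyloxy)phenyl]ethanone
Conditions: MeOH, PPh3, DIAD, THF, 0 °C → rt
Reagents that add atoms: methanol, CO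
Why: Mitsunobu O‑methylation alkylates the acidic chelated phenol under neutral conditions, so the base‑labile para‑acyl aryl silyl ether should not be cleaved.

**Step 8**
Reactants: 13 1‑[3‑iodo‑2‑methoxy‑4‑(triisopropylsilyloxy)phenyl]ethanone
Product: 14 methyl 2‑[3‑iodo‑2‑methoxy‑4‑(triisopropylsilyloxy)phenyl]acetate
Conditions: PhI(OAc)2 (1.2 eq), H2SO4 (1 eq), MeOH/HC(OMe)3, 60 °C
Reagents that add atoms: methanol, CO
Why: Iodine(III)‑mediated oxidative 1,2‑aryl migration of the methyl enol ether formed in situ (aryl methyl ketone to methyl arylacetate rearrangement) is favoured by the electron‑rich ortho‑methoxy/para‑silyloxy aryl group and should tolerate the aryl iodide and the acid‑stable TIPS ether.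

**Step 9**
Reactants: 14 methyl 2‑[3‑iodo‑2‑methoxy‑4‑(triisopropylsilyloxy)phenyl]acetate; 15 (E)‑4,4,5,5‑tetramethyl‑2‑(3‑methylbut‑1‑enyl)‑1,3,2‑dioxaborolane
Product: 16 methyl 2‑{2‑methoxy‑3‑[(E)‑3‑methylbut‑1‑enyl]‑4‑(triisopropylsilyloxy)phenyl}acetate
Conditions: Pd(OAc)2 (5 mol %), SPhos (10 mol %), K3PO4, toluene/H2O, 80 °C
Reagents that add atoms: none
Why: Suzuki–Miyaura coupling proceeds with retention of alkene geometry and should deliver the (E)‑3‑methylbut‑1‑enyl group, the biaryl phosphine being chosen for the di‑ortho‑substituted iodide.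

**Step 10**
Reactants: 16 methyl 2‑{2‑methoxy‑3‑[(E)‑3‑methylbut‑1‑enyl]‑4‑(triisopropylsilyloxy)phenyl}acetate
Product: 17 2‑{2‑methoxy‑3‑[(E)‑3‑methylbut‑1‑enyl]‑4‑(triisopropylsilyloxy)phenyl}acetic acid
Conditions: LiOH (1.5 eq), THF/H2O, 0 °C → rt; then 1 M HCl to pH 4
Reagents that add atoms: lithium hydroxide, [Li+].[OH-]
Why: Ester saponification with cold LiOH should leave the hindered, non‑activated aryl TIPS ether intact.

**Step 11**
Reactants: 17 2‑{2‑methoxy‑3‑[(E)‑3‑methylbut‑1‑enyl]‑4‑(triisopropylsilyloxy)phenyl}acetic acid; 18 (R)‑4‑benzyl‑1,3‑thiazolidine‑2‑thione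
Product: 19 (R)‑4‑benzyl‑3‑(2‑{2‑methoxy‑3‑[(E)‑3‑methylbut‑1‑enyl]‑4‑(triisopropylsilyloxy)phenyl}acetyl)‑1,3‑thiazolidine‑2‑thione
Conditions: DCC, DMAP (cat.), CH2Cl2, 0 °C → rt
Reagents that add atoms: none
Why: Carbodiimide/DMAP N‑acylation (Steglich type) of the thiazolidinethione gives the chiral thioimide that serves as enolate precursor, stereocontroller and activated acyl donor.

**Step 12**
Reactants: 19 (R)‑4‑benzyl‑3‑(2‑{2‑methoxy‑3‑[(E)‑3‑methylbut‑1‑enyl]‑4‑(triisopropylsilyloxy)phenyl}acetyl)‑1,3‑thiazolidine‑2‑thione; 9 [3,5‑bis(tert‑butyldimethylsilyloxy)‑4‑(3‑methylbut‑2‑enyl)phenoxy]methyl pivalate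
Product: 23 (3S)‑5,7‑bis(tert‑butyldimethylsilyloxy)‑3‑{2‑methoxy‑3‑[(E)‑3‑methylbut‑1‑enyl]‑4‑(triisopropylsilyloxy)phenyl}‑6‑(3‑methylbut‑2‑enyl)chroman‑4‑one, via chlorotitanium enolate 20 (not isolated), via aryl chloromethyl ether 21 (not isolated), via alkylated thioimide 22 (not isolated)
Conditions: 19, TiCl4 (1.05 eq), i‑Pr2NEt (1.0 eq), CH2Cl2, −78 → −40 °C; then 9 and TiCl4 (1.1 eq), −78 → −20 °C; then 0 °C; pH 7 buffer
Reagents that add atoms: none
Why: Proposed new method: TiCl4 converts 9 into the aryl chloromethyl ether 21 (an aryloxymethyl cation equivalent), which alkylates the chelated Z‑chlorotitanium enolate 20 at C‑3 to give 22; on warming, the O,S‑chelated N‑acyl thiazolidinethione of 22 acylates the flanking arene carbon and expels the auxiliary, so that C2–C3 and C4–C4a form in one flask as a formal [4+2] union of the C2=O1–C8a=C4a oxadiene cation with the C3=C4 enolate. The closest known reaction types are the alkylation of titanium enolates of chiral N‑acyl oxazolidinones and thiazolidinethiones with α‑chloro ethers and acetal‑derived oxocarbenium ions, the oxa‑Povarov annulation of aryl oxocarbenium ions, and Lewis‑acid Friedel–Crafts acylation with activated amides such as N‑acylbenzotriazoles; what is new is the thioimide itself as the Friedel–Crafts acyl donor, argued from its weak amide resonance (nitrogen lone pair drawn into C=S) and its bidentate activation by Ti(IV) opposite a triply oxygen‑activated arene in a six‑membered transition state. The pyranone ring closes by a 6‑exo‑trig SEAr acylation (addition–elimination at the thioimide carbonyl). The C‑3 stereocentre is set in the alkylation, the electrophile approaching the enolate face opposite the benzyl group of the (R)‑auxiliary, which should give (S); one equivalent of base leaves no free amine after enolisation and the cyclisation is run at or below 0 °C so that neither 22 nor 23 should epimerise. The step needs C‑alkylation of the enolate to outrun self‑condensation of the electron‑rich ether, which the far more nucleophilic titanium enolate and the bulky silyl ethers should secure, and it needs no regiocontrol in the ring closure because the two ortho carbons of 9 are equivalent.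

**Step 13**
Reactants: 23 (3S)‑5,7‑bis(tert‑butyldimethylsilyloxy)‑3‑{2‑methoxy‑3‑[(E)‑3‑methylbut‑1‑enyl]‑4‑(triisopropylsilyloxy)phenyl}‑6‑(3‑methylbut‑2‑enyl)chroman‑4‑one
Product: 24 (3S)‑5,7‑dihydroxy‑3‑{4‑hydroxy‑2‑methoxy‑3‑[(E)‑3‑methylbut‑1‑enyl]phenyl}‑6‑(3‑methylbut‑2‑enyl)chroman‑4‑one
Conditions: TBAF, AcOH (1:1, 4 eq), THF, 0 °C → rt
Reagents that add atoms: none
Why: Buffered fluoride desilylation cleaves the three aryl silyl ethers while acetic acid protonates the phenoxides formed, so the base‑labile C‑3 stereocentre should not be epimerised and no strong acid is present to cyclise the prenyl group onto the flanking phenols.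

**Compound list**
1 | 2‑iodobenzene‑1,3‑diol | Oc1cccc(O)c1I | starting material
2 | 1,3‑bis(tert‑butyldimethylsilyloxy)‑2‑iodobenzene | CC(C)(C)[Si](C)(C)Oc1cccc(O[Si](C)(C)C(C)(C)C)c1I | intermediate
3 | 1‑bromo‑3‑methylbut‑2‑ene | CC(C)=CCBr | starting material
4 | [2,6‑bis(tert‑butyldimethylsilyloxy)phenyl]magnesium chloride | CC(C)(C)[Si](C)(C)Oc1cccc(O[Si](C)(C)C(C)(C)C)c1[Mg]Cl | intermediate
5 | 1,3‑bis(tert‑butyldimethylsilyloxy)‑2‑(3‑methylbut‑2‑enyl)benzene | CC(C)=CCc1c(O[Si](C)(C)C(C)(C)C)cccc1O[Si](C)(C)C(C)(C)C | intermediate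
6 | 2‑[3,5‑bis(tert‑butyldimethylsilyloxy)‑4‑(3‑methylbut‑2‑enyl)phenyl]‑4,4,5,5‑tetramethyl‑1,3,2‑dioxaborolane | CC(C)=CCc1c(O[Si](C)(C)C(C)(C)C)cc(B2OC(C)(C)C(C)(C)O2)cc1O[Si](C)(C)C(C)(C)C | intermediate
7 | 3,5‑bis(tert‑butyldimethylsilyloxy)‑4‑(3‑methylbut‑2‑enyl)phenol | CC(C)=CCc1c(O[Si](C)(C)C(C)(C)C)cc(O)cc1O[Si](C)(C)C(C)(C)C | intermediate
8 | chloromethyl pivalate | CC(C)(C)C(=O)OCCl | starting material
9 | [3,5‑bis(tert‑butyldimethylsilyloxy)‑4‑(3‑methylbut‑2‑enyl)phenoxy]methyl pivalate | CC(C)(C)C(=O)OCOc1cc(O[Si](C)(C)C(C)(C)C)c(CC=C(C)C)c(O[Si](C)(C)C(C)(C)C)c1 | intermediate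
10 | 1‑(2,4‑dihydroxyphenyl)ethanone | CC(=O)c1ccc(O)cc1O | starting material
11 | 1‑(2,4‑dihydroxy‑3‑iodophenyl)ethanone | CC(=O)c1ccc(O)c(I)c1O | intermediate
12 | 1‑[2‑hydroxy‑3‑iodo‑4‑(triisopropylsilyloxy)phenyl]ethanone | CC(=O)c1ccc(O[Si](C(C)C)(C(C)C)C(C)C)c(I)c1O | intermediate
13 | 1‑[3‑iodo‑2‑methoxy‑4‑(triisopropylsilyloxy)phenyl]ethanone | COc1c(C(C)=O)ccc(O[Si](C(C)C)(C(C)C)C(C)C)c1I | intermediate
14 | methyl 2‑[3‑iodo‑2‑methoxy‑4‑(triisopropylsilyloxy)phenyl]acetate | COC(=O)Cc1ccc(O[Si](C(C)C)(C(C)C)C(C)C)c(I)c1OC | intermediate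
15 | (E)‑4,4,5,5‑tetramethyl‑2‑(3‑methylbut‑1‑enyl)‑1,3,2‑dioxaborolane | CC(C)/C=C/B1OC(C)(C)C(C)(C)O1 | starting material
16 | methyl 2‑{2‑methoxy‑3‑[(E)‑3‑methylbut‑1‑enyl]‑4‑(triisopropylsilyloxy)phenyl}acetate | COC(=O)Cc1ccc(O[Si](C(C)C)(C(C)C)C(C)C)c(/C=C/C(C)C)c1OC | intermediate
17 | 2‑{2‑methoxy‑3‑[(E)‑3‑methylbut‑1‑enyl]‑4‑(triisopropylsilyloxy)phenyl}acetic acid | COc1c(CC(=O)O)ccc(O[Si](C(C)C)(C(C)C)C(C)C)c1/C=C/C(C)C | intermediate
18 | (R)‑4‑benzyl‑1,3‑thiazolidine‑2‑thione | S=C1N[C@H](Cc2ccccc2)CS1 | starting material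
19 | (R)‑4‑benzyl‑3‑(2‑{2‑methoxy‑3‑[(E)‑3‑methylbut‑1‑enyl]‑4‑(triisopropylsilyloxy)phenyl}acetyl)‑1,3‑thiazolidine‑2‑thione | COc1c(CC(=O)N2C(=S)SC[C@H]2Cc2ccccc2)ccc(O[Si](C(C)C)(C(C)C)C(C)C)c1/C=C/C(C)C | intermediate
20 | trichlorotitanium (Z)‑enolate of 19 | COc1c(/C=C(\O[Ti](Cl)(Cl)Cl)N2C(=S)SC[C@H]2Cc2ccccc2)ccc(O[Si](C(C)C)(C(C)C)C(C)C)c1/C=C/C(C)C | intermediate
21 | 1,3‑bis(tert‑butyldimethylsilyloxy)‑5‑(chloromethoxy)‑2‑(3‑methylbut‑2‑enyl)benzene | ClCOc1cc(O[Si](C)(C)C(C)(C)C)c(CC=C(C)C)c(O[Si](C)(C)C(C)(C)C)c1 | intermediate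
22 | (R)‑4‑benzyl‑3‑[(2S)‑3‑[3,5‑bis(tert‑butyldimethylsilyloxy)‑4‑(3‑methylbut‑2‑enyl)phenoxy]‑2‑{2‑methoxy‑3‑[(E)‑3‑methylbut‑1‑enyl]‑4‑(triisopropylsilyloxy)phenyl}propanoyl]‑1,3‑thiazolidine‑2‑thione | COc1c([C@@H](COc2cc(O[Si](C)(C)C(C)(C)C)c(CC=C(C)C)c(O[Si](C)(C)C(C)(C)C)c2)C(=O)N2C(=S)SC[C@H]2Cc2ccccc2)ccc(O[Si](C(C)C)(C(C)C)C(C)C)c1/C=C/C(C)C | intermediate
23 | (3S)‑5,7‑bis(tert‑butyldimethylsilyloxy)‑3‑{2‑methoxy‑3‑[(E)‑3‑methylbut‑1‑enyl]‑4‑(triisopropylsilyloxy)phenyl}‑6‑(3‑methylbut‑2‑enyl)chroman‑4‑one | COc1c([C@H]2COc3cc(O[Si](C)(C)C(C)(C)C)c(CC=C(C)C)c(O[Si](C)(C)C(C)(C)C)c3C2=O)ccc(O[Si](C(C)C)(C(C)C)C(C)C)c1/C=C/C(C)C | intermediate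
24 | (3S)‑5,7‑dihydroxy‑3‑{4‑hydroxy‑2‑methoxy‑3‑[(E)‑3‑methylbut‑1‑enyl]phenyl}‑6‑(3‑methylbut‑2‑enyl)chroman‑4‑one (CNP0289142.1) | COc1c([C@H]2COc3cc(O)c(CC=C(C)C)c(O)c3C2=O)ccc(O)c1/C=C/C(C)C | target

**Step count and risks**
Total steps: 13. Longest linear sequence: 9 (steps 5–13, from 10 to 24).

Steps most likely to fail:

Step 12 (Proposed new method). The thioimide of 22 may prove too weak an acyl donor, so that ring closure stalls after the alkylation. On warming, the Lewis acid may instead induce β‑elimination of the aryloxide or erode the configuration at C‑3. The fallback is stepwise and uses known chemistry. It sets out from 22, which is isolated after a quench at −20 °C. LiOH/H2O2 in THF/H2O at 0 °C removes the auxiliary to give (2S)‑3‑[3,5‑bis(tert‑butyldimethylsilyloxy)‑4‑(3‑methylbut‑2‑enyl)phenoxy]‑2‑{2‑methoxy‑3‑[(E)‑3‑methylbut‑1‑enyl]‑4‑(triisopropylsilyloxy)phenyl}propanoic acid F1. TFAA in CH2Cl2 at 0 °C then closes the pyranone ring through the mixed anhydride, the classical Friedel–Crafts cyclisation of 3‑aryloxypropanoic acids to chroman‑4‑ones, and the route is rejoined at 23.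

Step 2. A silyl group may migrate from oxygen to the metalated carbon during the exchange, the exchange at the crowded iodide may be incomplete, or the aryl nucleophile may attack the tertiary end of prenyl bromide. The fallback avoids any aryl–metal species and takes both oxygens from a saturated ring. It sets out from 3: commercial cyclohexane‑1,3‑dione is C‑alkylated with 3 (aq. KOH) to 2‑(3‑methylbut‑2‑enyl)cyclohexane‑1,3‑dione F2. TBSOTf/Et3N converts this into the bis‑silyl dienol ether 1,3‑bis(tert‑butyldimethylsilyloxy)‑2‑(3‑methylbut‑2‑enyl)cyclohexa‑1,3‑diene F3, and DDQ dehydrogenation aromatises the ring to rejoin the route at 5.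

Step 3. Borylation or hydroboration may compete at the prenyl alkene, arene borylation beside the two bulky silyl ethers may be slow, or a silyl group may be lost in the oxidation. The fallback has all three oxygens present from the start and differentiates them by sterics instead of C–H functionalisation. It sets out from 3: commercial phloroglucinol is C‑prenylated with 3 (DBU, THF) to 2‑(3‑methylbut‑2‑enyl)benzene‑1,3,5‑triol F4. Exhaustive silylation (TBSCl, imidazole) gives 1,3,5‑tris(tert‑butyldimethylsilyloxy)‑2‑(3‑methylbut‑2‑enyl)benzene F5. One equivalent of KHF2 in MeOH at 0 °C should then remove the least hindered silyl group, the one para to the prenyl group, to rejoin the route at 7.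

**Further compounds**
F1 | step 12 | (2S)‑3‑[3,5‑bis(tert‑butyldimethylsilyloxy)‑4‑(3‑methylbut‑2‑enyl)phenoxy]‑2‑{2‑methoxy‑3‑[(E)‑3‑methylbut‑1‑enyl]‑4‑(triisopropylsilyloxy)phenyl}propanoic acid | COc1c([C@@H](COc2cc(O[Si](C)(C)C(C)(C)C)c(CC=C(C)C)c(O[Si](C)(C)C(C)(C)C)c2)C(=O)O)ccc(O[Si](C(C)C)(C(C)C)C(C)C)c1/C=C/C(C)C
F2 | step 2 | 2‑(3‑methylbut‑2‑enyl)cyclohexane‑1,3‑dione | O=C1CCCC(=O)C1CC=C(C)C
F3 | step 2 | 1,3‑bis(tert‑butyldimethylsilyloxy)‑2‑(3‑methylbut‑2‑enyl)cyclohexa‑1,3‑diene | CC(C)=CCC1=C(O[Si](C)(C)C(C)(C)C)CCC=C1O[Si](C)(C)C(C)(C)C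
F4 | step 3 | 2‑(3‑methylbut‑2‑enyl)benzene‑1,3,5‑triol | CC(C)=CCc1c(O)cc(O)cc1O
F5 | step 3 | 1,3,5‑tris(tert‑butyldimethylsilyloxy)‑2‑(3‑methylbut‑2‑enyl)benzene | CC(C)=CCc1c(O[Si](C)(C)C(C)(C)C)cc(O[Si](C)(C)C(C)(C)C)cc1O[Si](C)(C)C(C)(C)C
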